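The data come from a simulation for substances that don't exist, and the scatter is random.

Monday's flask and Wednesday's flask differ in their charge of nucleophile, and the south and west runs show what that charge does to the electrophile.

common to all: electrophile 10 mM

| charge | nucleophile | remark | time |
|---|---|---|---|
| south | 0.79 equiv | run made earlier |  |
| west | 1.4 equiv | run made earlier |  |
| Monday's | 0.950 equiv |  | 1.0 h |
| Wednesday's | 1.90 equiv |  | 1.0 h |

| run | time / min | electrophile / % | target / % |
|---|---|---|---|
| south | 3.00 | 63.8 | 26.7 |
| south | 6.00 | 51.6 | 34.8 |
| south | 12.0 | 38.9 | 39.0 |
| south | 20.0 | 31.3 | 35.5 |
| south | 40.0 | 20.7 | 31.5 |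
| west | 8.00 | 28.3 | 57.9 |
| west | 15.0 | 19.7 | 57.4 |
| west | 25.0 | 14.7 | 54.4 |
| west | 30.0 | 9.6 | 52.0 |
| west | 40.0 | 9.3 | 45.3 |

(standard deviation of a reading: 1 percentage point)

- part of the electrophile that has reacted at the end, Monday's
- part of the electrophile that has reacted at the end, Wednesday's
- what raising the equivalents of nucleophile from its lowest to its highest value here does to the part of the electrophile that has reacted (changes below 5 percentage points count as none) (it falls / it rises / no change)



I turn the trend round: for "no change", Wednesday's flask must keep its electrophile left within 5 percentage points of Monday's. South has lost 79.3% of its electrophile by 40.0 min on 0.79 equiv of nucleophile, so I guess that late electrophile goes by meeting electrophile. I therefore read from south's last two readings the tail constant g, the rise per minute of the reciprocal of the fraction of electrophile left: 0.0818 /min.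

Interpolating between south and west at 40.0 min puts Monday's flask at 17.7% left. Adding g over the last 20.0 min gives 13.7% left, so 86.3% reacted. "No change" then needs Wednesday's flask above 8.73% left. Yet west, on 1.4 equiv of nucleophile, reckons to 8.07% at that time, lower than that mark. The gap of 0.66 points is smaller than the scatter of one reading, 1 point, so this mark is thin. Within that scatter, the opposite outcome asks Wednesday's flask, on 1.90 equiv of nucleophile, to leave about as much electrophile as west or more, against the fall in electrophile left from south to west at 40.0 min.

The forecast says 88% (84% to 92%) for Monday's flask and 97% (94% to 99.5%) for Wednesday's, where “more nucleophile survives”, and its answer on the trend is: it rises. My Monday's figure is lower than its own.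

Monday's flask gives 86.7% and Wednesday's 99.5%, so the part reacted: it rises, by 13 points.

    electrophile + nucleophile → acid set free + target (k = 0.460 /M/s)
    nucleophile + acid set free ⇌ protonated nucleophile, settled at all times (K = 2200 /M)
    2 electrophile → homo dimer (k = 0.0310 /M/s)
    target → over-reaction product (k = 2.70 × 10⁻⁴ /s)

Monday's flask holds 13% electrophile at 1.00 h, against my 13.7%. Left until 4.0 h, g carries that flask's 13.3% down to 4.49%. It really holds 3.0% electrophile, and unbound nucleophile, the limiting reagent there, stands at 1.9% of its charge.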